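Locants used throughout (compound 28 is the target): C1 (benzoyl bridgehead), C2, C4 and C9 (ring ketones), C3 (quaternary), C5 (geranyl bridgehead), C6 (CH2), C7 (CH), C8 (CMe2), C10 (CH2 between C7 and C11), C11 (CH), C12 (CMe2), C13 (CH bearing 2-hydroxypropan-2-yl), C14 (CH2). Ring A is C1–C2–C3–C4–C5–C9, ring B is C1–C8–C7–C6–C5–C9, ring C is the cycloheptanone C3–C4–C5–C6–C7–C10–C11, ring D is the cyclopentane C3–C11–C12–C13–C14.

## Analysis of the target

Compound 28 is a bicyclo[3.3.1]nonane-2,4,9-trione (rings A and B) whose C3 and C7 are tied by the two-carbon bridge C10–C11, which makes a homoadamantane cage, and ring D is fused onto the C3–C11 bond. C1 carries the benzoyl group, C5 the geranyl chain, C8 and C12 are gem-dimethyl carbons and C13 carries the tertiary carbinol. There are six stereocentres (C1, C3, C5, C7, C11, C13) and one (E)-alkene. The cage itself couples C1, C3, C5 and C7, so the independent elements are the hand of the cage, C11 (ring D lies on the face of ring C away from C1) and C13 (carbinol side chain cis to C11–H and to C2). C1, C3 and C5 are quaternary, so none of the four ketones can enolise; the array is open to retro-Claisen cleavage by alkoxide or hydroxide. The geranyl diene tolerates neither strong acid nor hydrogenation, and the tertiary alcohol can eliminate or lactonise onto an activated C2. The difficulty lies in five crowded quaternary carbons, in relating C7 and C13 to C11, and in the fact that the last C–C bond creates a carbon without an acidic hydrogen, so no enolate sink drives it. The strategy rests on ring C: a cycloheptanone whose carbonyl C4 is flanked by C5 (which also bears the carboxyl-level C9) and C3, with C6–C7–C10–C11 as a four-carbon diene unit. That is the substitution pattern of a siloxyvinyl carbenoid plus diene [4+3] adduct.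

## Retrosynthetic reasoning

28 from 27: the tertiary alcohol is masked as a triethylsilyl ether through the endgame, because a free hydroxyl cis to an activated C2 on ring D would close a bridged lactone. The last step is therefore a desilylation that the polyketone survives.

27 from 25: the C1–C2 bond is cut last. C1 in 27 has no hydrogen, so an ester at C2 would be cleaved back by the liberated alkoxide. The forward step therefore uses the acid chloride 26 of keto acid 25 and the magnesium chelate of the 1,3-diketone, which makes the acylation irreversible. The tether fixes C1.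

25 from 23: two bonds are cut in one operation, C3–C2 (carboxylation of the C3 enolate) and C1–C9 (Claisen closure of ring B by the aryl ketone enolate on the C9 ester, through 24). Both ketones of 23 are held as enolates. This protects C4 against aldol addition and acyl migration, and leaves the C3 enolate ready for carboxylation on the face of C11–H.

23 from 22 and 22 from 20 and 21: silylation, and before it the C5–geranyl bond. C5 is the carbon between C4 and C9, so a carbonate base alkylates it without touching the aryl ketone. The geranyl group comes after the hydrogenation and the acid step, which it would not survive.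

20 from 18: the C12–C13 bond of ring D is cut. Forward, the tertiary alcohol at C12 ionises and the cis prenyl group on C3 closes the five-membered ring; the new tertiary cation is trapped by an oxygen nucleophile (via 19). This one step makes C12 quaternary, sets C13 and installs the carbinol.

18 from 17: C7–H is added by hydrogenation. The hydrogen must enter cis to the C11 side chain, against the steric bias. The step is therefore placed before ring D closure, while the C12 hydroxyl is free to direct the catalyst.

17 from 16, and 16 from 5 and 14: after desilylation, ring C is cut at C5–C6 and C3–C11. Forward, the carbenoid from 5 cyclopropanates the terminal alkene of 14 and the cis-divinylcyclopropane 15 rearranges. This gives the seven-membered ring, the C4 oxygen, C9 on C5, and C3 and C11 in the cis relation that ring D needs.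

5 from 4, 3, 1 and 2: silyl enol ether formation, diazo transfer and γ-alkylation of the dianion of 1 with 2.

14 from 10 and 11: the C8 quaternary carbon is cut by conjugate addition of the 2-metallated diene 12 (from 10) to enone 11; the product is released from enol ether 13. This brings in the phenacyl carbon C1 and the benzoyl group in one piece.

10 from 8 and 9, and 8 from 7 and 6: cross-coupling of the (E)-alkenylboronate with one C–Br bond of 9; the boronate comes from hydroboration of the silylated alkynol.

## Alternatives that were turned down

Alternative 1: Ring D is cut at C11–C12 and C3–C14 and made first by a Danheiser [3+2] annulation. A Lewis acid activates an alkylidene malonate, the CMe2 end of an allenylsilane adds to its β-carbon, silicon migrates and the malonate enolate closes on the vinyl cation, giving silylcyclopentene A1.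
- For it: C3 arrives quaternary with both of its carbonyl carbons (C2 and C4) in one step, without any facial question at C3, and no hydrogenation is needed. On this point it is stronger than the chosen route, which must carboxylate a crowded C3 enolate.
- Against it: C11 is formed in an intermolecular addition whose only control element, C7, sits two bonds away through a methylene group. The vinylsilane carbon must still be turned into the C13 carbinol stereocentre by several steps. The cage would close by Claisen reactions of the cyclohexanone α-carbons, leaving C1 and C5 as bridgehead CH groups that must be benzoylated and geranylated late, next to quaternary carbons.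
- Comparison: the chosen route sets C11 by catalyst control, derives C7 and C13 from it, and brings C9, the benzoyl group and the geranyl group in by ordinary enolate chemistry before the cage exists.

Alternative 2: The two seven-membered rings are cut together by an intramolecular de Mayo sequence. Irradiation adds the enone of an O-silylated 2-carbomethoxycyclopentane-1,3-dione across a tethered vinyl group (C5–C6 and C7–C10), and fluoride-triggered retro-aldol opening of the cyclobutane gives A2.
- For it: very fast build-up of complexity; C3, ring D and C13 are in place before the ring expansion. In step count to the bicyclo[3.3.2] core it is stronger than the chosen route.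
- Against it: the regiochemistry (straight or crossed) and facial course of the photocycloaddition are uncertain. C10 emerges as a ketone that must be removed in the presence of several others. C9 still has to bridge C1 and C5, and both then need late bridgehead substitution.
- Comparison: the chosen route carries no surplus oxygen and has C9 on C5 from the key step.

Alternative 3: The C1–C8 bond is cut by a semipinacol ring expansion. A kinetic enolate next to a tertiary carbinol is trapped by a hypervalent iodine oxidant and the CMe2 carbon migrates, giving the bicyclo[3.3.1]nonane A3.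
- For it: the shortest access to the bicyclic trione with geranyl on C5 and gem-dimethyl on C8; bridgehead benzoylation is a known type of endgame. On step economy to the core it is stronger.
- Against it: everything that defines this target is postponed. The C3–C11 bond, ring D with quaternary C12, and the C13 carbinol would have to come from a late cascade across a C7 prenyl group and a second prenyl unit on C3, in competition with the geranyl alkenes and with no element that controls C11 and C13. The C7 substituent must also be axial to reach C3.
- Comparison: the chosen route fixes C11 first and builds each further centre from it in separate, controllable steps.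

Key step: step 8

Remark on the chemistry: the (R)-antipode of Rh2(PTAD)4 is taken to give the (3R,4R) adduct 16; if the sense of induction is the opposite, the (S)-antipode is used with no other change.

## Route

Step 1
Reactants: 1 methyl acetoacetate; 2 prenyl bromide
Product: 3 methyl 7-methyl-3-oxooct-6-enoate
Conditions: NaH, THF, 0 °C; n-BuLi, 0 °C; 2, 0 to 23 °C; 1 M HCl
Reagents that add atoms: none
Why: Dianion alkylation of a β-keto ester (Weiler): the more basic γ-carbanion reacts with the allylic bromide and the α-position is left untouched.

Step 2
Reactants: 3 methyl 7-methyl-3-oxooct-6-enoate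
Product: 4 methyl 2-diazo-7-methyl-3-oxooct-6-enoate
Conditions: 4-acetamidobenzenesulfonyl azide, Et3N, MeCN, 0 to 23 °C
Reagents that add atoms: 4-acetamidobenzenesulfonyl azide, CC(=O)Nc1ccc(cc1)S(=O)(=O)N=[N+]=[N-]
Why: Regitz diazo transfer to the activated methylene of a β-keto ester.

Step 3
Reactants: 4 methyl 2-diazo-7-methyl-3-oxooct-6-enoate
Product: 5 methyl (Z)-2-diazo-3-(tert-butyldimethylsilyloxy)-7-methylocta-3,6-dienoate
Conditions: TBSOTf, Et3N, CH2Cl2, 0 °C
Reagents that add atoms: tert-butyldimethylsilyl triflate, CC(C)(C)[Si](C)(C)OS(=O)(=O)C(F)(F)F
Why: Soft enolisation and O-silylation of the diazo ketone; the alkyl chain settles trans to the bulky diazoacetate unit, which gives the (Z)-enol ether the Cope step needs.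

Step 4
Reactants: 6 2-methylbut-3-yn-2-ol
Product: 7 triethyl[(2-methylbut-3-yn-2-yl)oxy]silane
Conditions: TESOTf, 2,6-lutidine, CH2Cl2, 0 °C
Reagents that add atoms: triethylsilyl triflate, CC[Si](CC)(CC)OS(=O)(=O)C(F)(F)F
Why: Silylation of a tertiary alcohol with a silyl triflate; the ether keeps the hydroxyl out of O–H insertion in step 8.

Step 5
Reactants: 7 triethyl[(2-methylbut-3-yn-2-yl)oxy]silane
Product: 8 (E)-triethyl{[2-methyl-4-(4,4,5,5-tetramethyl-1,3,2-dioxaborolan-2-yl)but-3-en-2-yl]oxy}silane
Conditions: pinacolborane, Cp2Zr(H)Cl (5 mol%), Et3N (10 mol%), 60 °C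
Reagents that add atoms: pinacolborane, CC1(C)OBOC1(C)C
Why: Zirconocene-catalysed syn hydroboration of a terminal alkyne puts boron on the terminal carbon and gives the (E)-alkenylboronate.

Step 6
Reactants: 8 the (E)-alkenylboronate; 9 1,1-dibromoethene
Product: 10 (E)-[(5-bromo-2-methylhexa-3,5-dien-2-yl)oxy]triethylsilane
Conditions: Pd(PPh3)4 (5 mol%), aq. K3PO4, THF, 23 °C, 9 in excess
Reagents that add atoms: none
Why: Suzuki–Miyaura coupling at one C–Br bond of the 1,1-dibromoalkene; the remaining bromide sits on a more hindered 2-bromodiene and 9 is in excess, so single coupling should prevail, with retention of the (E)-geometry.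

Step 7
Reactants: 10 the 2-bromodiene; 11 3-methyl-1-phenylbut-2-en-1-one
Product: 14 (E)-3,3,7-trimethyl-4-methylidene-1-phenyl-7-(triethylsilyloxy)oct-5-en-1-one, via dienylmagnesium bromide 12 (not isolated), via trimethylsilyl enol ether 13 (not isolated)
Conditions: Mg, THF, 40 °C; CuBr·SMe2 (10 mol%), TMSCl, 11, THF, −78 to −30 °C; 1 M HCl, 0 °C
Reagents that add atoms: none
Why: Copper-catalysed conjugate addition of an alkenyl Grignard reagent to a β,β-disubstituted enone, accelerated by TMSCl, creates the C8 quaternary carbon; the metallated diene reacts at the metal-bearing carbon, so the (E)-diene is carried over intact.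

Step 8
Reactants: 5 the siloxyvinyl diazoacetate; 14 the diene ketone
Product: 16 methyl (3R,4R)-2-(tert-butyldimethylsilyloxy)-3-prenyl-4-[2-(triethylsilyloxy)propan-2-yl]-6-(2-methyl-4-oxo-4-phenylbutan-2-yl)cyclohepta-1,5-diene-1-carboxylate, via cis-divinylcyclopropane 15 (not isolated)
Conditions: Rh2(R-PTAD)4 (1 mol%), hexanes, −40 to 23 °C, slow addition of 5; then 60 °C
Reagents that add atoms: none
Why: Loss of dinitrogen from 5 at the dirhodium tetracarboxylate (divalent rhodium) gives the rhodium-bound siloxyvinyl carbenoid, which cyclopropanates the terminal 1,1-disubstituted alkene of 14 (C5–C6 bond and, for the moment, C5–C7) to give 15. Cope rearrangement of 15 through the boat transition state breaks C5–C7 and forms C3–C11; this [3,3] shift, not an exo or endo attack, closes the seven-membered ring C. The closest known reaction is the enantioselective formal [4+3] cycloaddition of siloxyvinyl diazoacetates with dienes under chiral dirhodium carboxylates. C11 is set by the face on which the chiral catalyst lets the alkene meet the carbenoid, carried through the boat. C3 is set relative to C11 by the boat geometry: the (E)-diene terminus and the vinyl terminus whose prenyl CH2 is trans to the carbenoid carbon both turn their substituents outward, which makes them cis. The step needs site selectivity, which the substrate secures because the trans-disubstituted neopentyl alkene and the trisubstituted prenyl alkene are poor partners for donor/acceptor carbenoids and the prenyl chain of 5 is held trans to the carbenoid carbon. It needs the cis cyclopropane (diene vinyl cis to the siloxyvinyl group, trans to the ester), since a trans isomer could rearrange only after a thermal epimerisation that costs optical purity. It also needs reaction at the carbenoid carbon, not at the vinyl terminus, which the siloxy group and the hydrocarbon solvent favour.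

Step 9
Reactants: 16 the silyl enol ether cycloheptadiene
Product: 17 methyl (3R,4R)-4-(2-hydroxypropan-2-yl)-6-(2-methyl-4-oxo-4-phenylbutan-2-yl)-2-oxo-3-prenylcyclohept-5-ene-1-carboxylate (C1 epimers and enol form)
Conditions: HF·pyridine, THF, 0 to 23 °C
Reagents that add atoms: none
Why: Fluoride cleaves the silyl enol ether and the tertiary silyl ether under buffered conditions that do not enolise C3, so the cis relation from step 8 is kept.

Step 10
Reactants: 17 the cycloheptenone keto ester alcohol
Product: 18 methyl (3R,4R,6R)-4-(2-hydroxypropan-2-yl)-6-(2-methyl-4-oxo-4-phenylbutan-2-yl)-2-oxo-3-prenylcycloheptane-1-carboxylate (new hydrogen at C7 of the target cis to the carbinol side chain)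
Conditions: [Rh(nbd)(dppb)]BF4 (10 mol%), H2 (70 bar), CH2Cl2, 23 °C
Reagents that add atoms: none
Why: Hydroxyl-directed homogeneous hydrogenation: the tertiary carbinol binds the cationic rhodium bisphosphine complex and both hydrogens reach the homoallylic ring alkene from the face of the carbinol side chain, which sets C7 against the steric bias. Non-coordinating trisubstituted alkenes such as the prenyl group are reduced only slowly by this class of catalyst.

Step 11
Reactants: 18 the cycloheptanone keto ester alcohol
Product: 20 methyl 2-(2-hydroxypropan-2-yl)-3,3-dimethyl-5-(2-methyl-4-oxo-4-phenylbutan-2-yl)-8-oxodecahydroazulene-7-carboxylate (cis ring fusion; 2-substituent cis and 5-H trans to the ring-fusion hydrogens; C7 epimers and enol form), via tertiary trifluoroacetate 19 (not isolated)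
Conditions: CF3CO2H, CH2Cl2, −20 to 0 °C; evaporate; K2CO3, MeOH, 0 °C
Reagents that add atoms: trifluoroacetic acid, OC(=O)C(F)(F)F
Why: Cation–olefin cyclisation: the C12 cation is captured 5-exo by the CH terminus of the cis prenyl group (C12–C13 bond), and the new tertiary cation is trapped by trifluoroacetate, which methanolysis removes. The side chain at C13 takes the convex face, away from ring C. Hydride shift from C11 is disfavoured because it would move the charge towards the ketone.

Step 12
Reactants: 20 the bicyclic keto ester alcohol; 21 geranyl bromide
Product: 22 the C5-geranylated bicyclic keto ester (geranyl on the face of ring D; CO2Me cis to the C7 side chain)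
Conditions: Cs2CO3, DMF, 0 °C
Reagents that add atoms: none
Why: C-Alkylation of a β-keto ester enolate with an allylic bromide; carbonate deprotonates neither the aryl ketone nor the alcohol. The bulky C7 substituent is expected to hold ring C with that group equatorial, so the new bond forms axially and anti to it, which is the arrangement ring B closure needs.

Step 13
Reactants: 22 the geranylated keto ester alcohol
Product: 23 the triethylsilyl ether of 22
Conditions: TESOTf, 2,6-lutidine, CH2Cl2, −78 °C
Reagents that add atoms: triethylsilyl triflate, CC[Si](CC)(CC)OC(=O)... see note below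
Why: Silylation of the tertiary alcohol at low temperature is faster than silyl enol ether formation at the two hindered ketones; the ether prevents lactonisation onto C2 in step 15.

Note to step 13: the reagent is triethylsilyl triflate, SMILES CC[Si](CC)(CC)OS(=O)(=O)C(F)(F)F, as in step 4.

Step 14
Reactants: 23 the silyl-protected geranyl keto ester
Product: 25 the C3 carboxylic acid of the ring B diketone (CO2H on C3 on the face of C11–H, under C1), via bicyclic diketone bis-enolate 24 (not isolated)
Conditions: add 23 to LiN(i-Pr)2 (4 equiv), THF, −78 °C; 0 °C; −78 °C, CO2; cold 1 M HCl; used at once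
Reagents that add atoms: carbon dioxide, O=C=O
Why: Excess amide base turns both ketones into enolates, so only the ester is electrophilic; this shuts off aldol addition to C4 and the acyl migration that would follow. The aryl ketone enolate closes the six-membered ring B on the C9 ester (Dieckmann-type Claisen condensation, driven by deprotonation of the 1,3-diketone). The remaining C3 enolate is carboxylated on the face of C11–H, the only face that keeps ring D cis-fused.

Step 15
Reactants: 25 the keto acid
Product: 27 the triethylsilyl ether of the target, via acid chloride 26 (not isolated)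
Conditions: 1-chloro-N,N,2-trimethylprop-1-en-1-amine, CH2Cl2, 0 °C; MgCl2, Et3N, MeCN, 0 to 23 °C
Reagents that add atoms: none
Why: The acid chloride forms under neutral conditions and the magnesium chelate of the 1,3-diketone is C-acylated (magnesium-mediated C-acylation of 1,3-dicarbonyl compounds, here intramolecular, closing ring A and the second seven-membered ring). Chloride as the leaving group makes formation of the hydrogen-free C1 irreversible, where an ester would be cleaved back by retro-Claisen. The tether reaches only one face of C1, so the benzoyl group ends exo.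

Step 16
Reactants: 27 the silyl-protected cage
Product: 28 the target
Conditions: HF·pyridine, pyridine, THF, 0 °C
Reagents that add atoms: none
Why: Weakly acidic, non-nucleophilic desilylation frees the tertiary alcohol without attacking the non-enolisable polyketone or the geranyl diene.

## Compound list

1 | methyl acetoacetate | COC(=O)CC(C)=O | starting material
2 | prenyl bromide | CC(C)=CCBr | starting material
3 | methyl 7-methyl-3-oxooct-6-enoate | COC(=O)CC(=O)CCC=C(C)C | intermediate
4 | methyl 2-diazo-7-methyl-3-oxooct-6-enoate | COC(=O)C(=[N+]=[N-])C(=O)CCC=C(C)C | intermediate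
5 | methyl (Z)-2-diazo-3-(tert-butyldimethylsilyloxy)-7-methylocta-3,6-dienoate | COC(=O)C(=[N+]=[N-])/C(O[Si](C)(C)C(C)(C)C)=C/CC=C(C)C | intermediate
6 | 2-methylbut-3-yn-2-ol | CC(C)(O)C#C | starting material
7 | triethyl[(2-methylbut-3-yn-2-yl)oxy]silane | CC[Si](CC)(CC)OC(C)(C)C#C | intermediate
8 | (E)-triethyl{[2-methyl-4-(4,4,5,5-tetramethyl-1,3,2-dioxaborolan-2-yl)but-3-en-2-yl]oxy}silane | CC[Si](CC)(CC)OC(C)(C)/C=C/B1OC(C)(C)C(C)(C)O1 | intermediate
9 | 1,1-dibromoethene | C=C(Br)Br | starting material
10 | (E)-[(5-bromo-2-methylhexa-3,5-dien-2-yl)oxy]triethylsilane | C=C(Br)/C=C/C(C)(C)O[Si](CC)(CC)CC | intermediate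
11 | 3-methyl-1-phenylbut-2-en-1-one | CC(C)=CC(=O)c1ccccc1 | starting material
12 | bromo[(E)-5-methyl-5-(triethylsilyloxy)hexa-1,3-dien-2-yl]magnesium | C=C([Mg]Br)/C=C/C(C)(C)O[Si](CC)(CC)CC | intermediate (not isolated)
13 | trimethylsilyl enol ether of 14 | C=C(/C=C/C(C)(C)O[Si](CC)(CC)CC)C(C)(C)C=C(O[Si](C)(C)C)c1ccccc1 | intermediate (not isolated)
14 | (E)-3,3,7-trimethyl-4-methylidene-1-phenyl-7-(triethylsilyloxy)oct-5-en-1-one | C=C(C(C)(C)CC(=O)c1ccccc1)/C=C/C(C)(C)O[Si](CC)(CC)CC | intermediate
15 | cis-divinylcyclopropane: methyl 1-[(Z)-siloxyvinyl]-2-[(E)-alkenyl]-2-(2-methyl-4-oxo-4-phenylbutan-2-yl)cyclopropane-1-carboxylate, the two alkenyl groups cis | COC(=O)[C@@]1(/C(O[Si](C)(C)C(C)(C)C)=C/CC=C(C)C)C[C@]1(C(C)(C)CC(=O)c2ccccc2)/C=C/C(C)(C)O[Si](CC)(CC)CC | intermediate (not isolated)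
16 | methyl (3R,4R)-2-(tert-butyldimethylsilyloxy)-3-prenyl-4-[2-(triethylsilyloxy)propan-2-yl]-6-(2-methyl-4-oxo-4-phenylbutan-2-yl)cyclohepta-1,5-diene-1-carboxylate | COC(=O)C1=C(O[Si](C)(C)C(C)(C)C)[C@H](CC=C(C)C)[C@H](C(C)(C)O[Si](CC)(CC)CC)C=C(C(C)(C)CC(=O)c2ccccc2)C1 | intermediate
17 | methyl (3R,4R)-4-(2-hydroxypropan-2-yl)-6-(2-methyl-4-oxo-4-phenylbutan-2-yl)-2-oxo-3-prenylcyclohept-5-ene-1-carboxylate, C1 epimers and enol | COC(=O)C1CC(C(C)(C)CC(=O)c2ccccc2)=C[C@@H](C(C)(C)O)[C@@H](CC=C(C)C)C1=O | intermediate
18 | methyl (3R,4R,6R)-4-(2-hydroxypropan-2-yl)-6-(2-methyl-4-oxo-4-phenylbutan-2-yl)-2-oxo-3-prenylcycloheptane-1-carboxylate | COC(=O)C1C[C@H](C(C)(C)CC(=O)c2ccccc2)C[C@@H](C(C)(C)O)[C@@H](CC=C(C)C)C1=O | intermediate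
19 | trifluoroacetate of 20 | COC(=O)C1C[C@H](C(C)(C)CC(=O)c2ccccc2)C[C@H]3C(C)(C)[C@H](C(C)(C)OC(=O)C(F)(F)F)C[C@H]3C1=O | intermediate (not isolated)
20 | methyl 2-(2-hydroxypropan-2-yl)-3,3-dimethyl-5-(2-methyl-4-oxo-4-phenylbutan-2-yl)-8-oxodecahydroazulene-7-carboxylate, cis-fused, 2-substituent cis and 5-H trans to the ring-fusion hydrogens | COC(=O)C1C[C@H](C(C)(C)CC(=O)c2ccccc2)C[C@H]3C(C)(C)[C@H](C(C)(C)O)C[C@H]3C1=O | intermediate
21 | geranyl bromide | CC(C)=CCC/C(C)=C/CBr | starting material
22 | 7-geranyl derivative of 20, geranyl trans to the ring-fusion hydrogens, ester cis to the 5-side chain | COC(=O)[C@]1(C/C=C(\C)CCC=C(C)C)C[C@H](C(C)(C)CC(=O)c2ccccc2)C[C@H]3C(C)(C)[C@H](C(C)(C)O)C[C@H]3C1=O | intermediate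
23 | triethylsilyl ether of 22 | COC(=O)[C@]1(C/C=C(\C)CCC=C(C)C)C[C@H](C(C)(C)CC(=O)c2ccccc2)C[C@H]3C(C)(C)[C@H](C(C)(C)O[Si](CC)(CC)CC)C[C@H]3C1=O | intermediate
24 | ring B diketone (C1–C9 formed; C1–H and C3–H; present as its bis-enolate; drawn neutral) | CC(C)=CCC/C(C)=C/C[C@@]1(C(=O)C(C(=O)c2ccccc2)C3(C)C)C[C@H]3C[C@H]4C(C)(C)[C@H](C(C)(C)O[Si](CC)(CC)CC)C[C@H]4C1=O | intermediate (not isolated)
25 | C3 carboxylic acid of 24, CO2H cis to C11–H | CC(C)=CCC/C(C)=C/C[C@@]1(C(=O)C(C(=O)c2ccccc2)C3(C)C)C[C@H]3C[C@H]4C(C)(C)[C@H](C(C)(C)O[Si](CC)(CC)CC)C[C@@]4(C(=O)O)C1=O | intermediate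
26 | acid chloride of 25 | CC(C)=CCC/C(C)=C/C[C@@]1(C(=O)C(C(=O)c2ccccc2)C3(C)C)C[C@H]3C[C@H]4C(C)(C)[C@H](C(C)(C)O[Si](CC)(CC)CC)C[C@@]4(C(=O)Cl)C1=O | intermediate (not isolated)
27 | triethylsilyl ether of the target | CC(C)=CCC/C(C)=C/C[C@@]12C[C@H]3C[C@H]4C(C)(C)[C@H](C(C)(C)O[Si](CC)(CC)CC)C[C@]4(C1=O)C(=O)[C@@](C(=O)c1ccccc1)(C2=O)C3(C)C | intermediate
28 | CNP0164095.1 | CC(C)=CCC/C(C)=C/C[C@@]12C[C@H]3C[C@H]4C(C)(C)[C@H](C(C)(C)O)C[C@]4(C1=O)C(=O)[C@@](C(=O)c1ccccc1)(C2=O)C3(C)C | target

## Step count and least certain steps

Total: 16 steps. Longest linear sequence: 13 steps (steps 4 to 16, from 6); steps 1 to 3 form the second branch, which joins at step 8.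

Step 8 (key step). The reacting alkene of 14 carries a tertiary alkyl group, so cyclopropanation may be slow against carbene dimerisation. Part of the cyclopropane may form with the two alkenyl groups trans; that isomer rearranges only after a thermal epimerisation, which lowers the optical purity. The catalyst may also discriminate the faces poorly on this hindered diene. Fallback, with the stereocontrol moved from the catalyst to an auxiliary: it sets out from 3. Exchange of the ester with (R)-pantolactone (or its antipode, as the sense requires) gives the pantolactonyl keto ester F1; diazo transfer gives F2 and silylation gives the siloxyvinyl diazo ester F3. Reaction of F3 with 14 under achiral Rh2(O2CC7H15)4 gives the diastereomeric adduct F4, which can be purified as a single diastereomer. HF·pyridine gives the keto ester alcohol F5, and ester exchange in methanol (DMAP, toluene, 80 °C, through the acyl ketene) returns to the route at 17.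

Step 10. The ring alkene carries a quaternary substituent and the director is a tertiary alcohol, so turnover at rhodium may be slow; forcing conditions would then reduce or isomerise the prenyl group as well. Fallback, with the prenyl alkene masked and a more active catalyst: it sets out from 16. Epoxidation of the prenyl alkene with mCPBA (the ring alkene is hindered and the enol ether is electron-poor) gives epoxide F6 as a mixture at the oxirane carbon. HF·pyridine gives F7, and hydroxyl-directed hydrogenation with [Ir(cod)(PCy3)(py)]PF6 gives F8. Deoxygenation of the epoxide (CH3ReO3 catalyst, PPh3) returns to the route at 18.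

Step 11. The C12 cation may be captured across ring C by the enol carbon C5 of the keto ester, or lose a proton, and the product alcohol can ionise again in the acid, so the outcome depends on a competition between several cation pathways. Fallback, with ring closure and hydration separated: it sets out from 18. Cyclisation with BF3·OEt2 at −78 °C, ended by proton loss, gives the isopropenyl compound F9. Mukaiyama hydration (Co(acac)2, PhSiH3, O2) then places the hydroxyl at the tertiary carbon under neutral conditions and returns to the route at 20.

Step 12. Facial selectivity at C5 rests on a conformational argument for a seven-membered ring, and the cis-fused ring D may steer the electrophile to the other face; the wrong epimer cannot close ring B. Fallback, with catalyst control in place of substrate control: it sets out from 20. Palladium-catalysed allylic alkylation of the keto ester with geranyl methyl carbonate and a chiral bisphosphine ligand of the matching hand returns directly to 22.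

Step 14. The carboxylation has to take place on the concave side of the bridged bis-enolate, under C1, where access is restricted; C-carboxylation may be slow and revert. If C4 is not fully enolised before ring B closes, aldol addition and acyl migration can intervene. Fallback, with the carboxyl installed before ring B exists: it sets out from 23. The aryl ketone is masked as its tert-butyldimethylsilyl enol ether F10 (TBSOTf, Et3N). The C3 enolate (LiN(i-Pr)2) is carboxylated with CO2 on the open bicycle, and buffered n-Bu4NF work-up frees the aryl ketone to give keto acid F11. LiN(SiMe3)2 (excess) then closes ring B by the Claisen condensation and returns to the route at 25.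

## Further compounds

F1 | step 8 | (R)-pantolactonyl 7-methyl-3-oxooct-6-enoate | CC1(C)COC(=O)[C@@H]1OC(=O)CC(=O)CCC=C(C)C
F2 | step 8 | (R)-pantolactonyl 2-diazo-7-methyl-3-oxooct-6-enoate | CC1(C)COC(=O)[C@@H]1OC(=O)C(=[N+]=[N-])C(=O)CCC=C(C)C
F3 | step 8 | (R)-pantolactonyl (Z)-2-diazo-3-(tert-butyldimethylsilyloxy)-7-methylocta-3,6-dienoate | CC1(C)COC(=O)[C@@H]1OC(=O)C(=[N+]=[N-])/C(O[Si](C)(C)C(C)(C)C)=C/CC=C(C)C
F4 | step 8 | pantolactonyl ester analogue of 16 | CC1(C)COC(=O)[C@@H]1OC(=O)C2=C(O[Si](C)(C)C(C)(C)C)[C@H](CC=C(C)C)[C@H](C(C)(C)O[Si](CC)(CC)CC)C=C(C(C)(C)CC(=O)c3ccccc3)C2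
F5 | step 8 | pantolactonyl ester analogue of 17 | CC1(C)COC(=O)[C@@H]1OC(=O)C2CC(C(C)(C)CC(=O)c3ccccc3)=C[C@@H](C(C)(C)O)[C@@H](CC=C(C)C)C2=O
F6 | step 10 | prenyl epoxide of 16 (epimers at the oxirane carbon) | COC(=O)C1=C(O[Si](C)(C)C(C)(C)C)[C@H](CC2OC2(C)C)[C@H](C(C)(C)O[Si](CC)(CC)CC)C=C(C(C)(C)CC(=O)c3ccccc3)C1
F7 | step 10 | prenyl epoxide of 17 | COC(=O)C1CC(C(C)(C)CC(=O)c2ccccc2)=C[C@@H](C(C)(C)O)[C@@H](CC3OC3(C)C)C1=O
F8 | step 10 | prenyl epoxide of 18 | COC(=O)C1C[C@H](C(C)(C)CC(=O)c2ccccc2)C[C@@H](C(C)(C)O)[C@@H](CC3OC3(C)C)C1=O
F9 | step 11 | isopropenyl analogue of 20 (prop-1-en-2-yl in place of 2-hydroxypropan-2-yl) | COC(=O)C1C[C@H](C(C)(C)CC(=O)c2ccccc2)C[C@H]3C(C)(C)[C@H](C(C)=C)C[C@H]3C1=O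
F0 | step 12 | none | none
F10 | step 14 | tert-butyldimethylsilyl enol ether of the aryl ketone of 23 | COC(=O)[C@]1(C/C=C(\C)CCC=C(C)C)C[C@H](C(C)(C)C=C(O[Si](C)(C)C(C)(C)C)c2ccccc2)C[C@H]3C(C)(C)[C@H](C(C)(C)O[Si](CC)(CC)CC)C[C@H]3C1=O
F11 | step 14 | C3 carboxylic acid of 23 (ring B still open) | COC(=O)[C@]1(C/C=C(\C)CCC=C(C)C)C[C@H](C(C)(C)CC(=O)c2ccccc2)C[C@H]3C(C)(C)[C@H](C(C)(C)O[Si](CC)(CC)CC)C[C@@]3(C(=O)O)C1=O
A1 | alternative 1 | 3-silylcyclopent-3-ene-1,1-dicarboxylate with gem-dimethyl and the C7 side chain | COC(=O)C1(C(=O)OC)C=C([Si](C)(C)C)C(C)(C)[C@@H]1C[C@@H]2CCC3(OCCO3)CC2(C)C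
A2 | alternative 2 | bicyclo[3.3.2]decane keto ester fused to the cyclopentane | COC(=O)[C@@H]1C[C@H]2C(=O)[C@H]3C(C)(C)[C@H](C(C)(C)O)C[C@]3(C1=O)C(=O)CC2(C)C
A3 | alternative 3 | 5-geranyl-7-prenyl-8,8-dimethylbicyclo[3.3.1]nonane-2,4,9-trione methyl enol ether | CC(C)=CCC/C(C)=C/C[C@@]12C[C@@H](CC=C(C)C)C(C)(C)[C@H](C2=O)C(=O)C=C1OC
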